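(Its constants are those of an exercise; the flask was simulated.)

**Slow drift.** Slowness is what you work with here: target turns into its isomer slowly, so the reading depends on how old the material is when you take it. The vessels differ in that age.

| flask | starting material | catalyst | remark | time |
|---|---|---|---|---|
| south-east | 13 mM | 0.5 mol% | a single well-mixed tank run continuously and read at steady state, 2.5 d in it on average |  |
| west | 13 mM (fed, over 2.50 d) | 0.5 mol% | all but starting material at the start; starting material goes in evenly over 2.50 d, the run ends at 2.5 d | 2.5 d |
| north-east | 13 mM | 0.5 mol% | everything together in a closed stirred flask, run for 2.5 d | 2.5 d |

    starting material + catalyst ⇌ target + catalyst, rate k1*[starting material]*[catalyst] forward; the back reaction follows from the equilibrium constant (K1 = 9.9, k1 = 0.741 M⁻¹ s⁻¹)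
    target ⇌ isomer of the product (K2 = 0.511, k2 = 2.86 × 10⁻⁶ s⁻¹)
    isomer of the product ⇌ starting material (k3 = 2.58 × 10⁻⁷ s⁻¹)

- the stated concentrations are those of everything mixed, before any reaction; amounts are the same in each set-up
- the feed brings no volume worth counting
- run time (west): 2.5 d

- the set-up with the highest share of target in all that became target or isomer of the product, at the outlet or at the end ("none" if the first two lie within 2 percentage points) (south-east / west / north-east / none)
- share of target in all that became target or isomer of the product, at the outlet or at the end, south-east
- share of target in all that became target or isomer of the product, at the outlet or at the end, west
- share of target in all that became target or isomer of the product, at the outlet or at the end, north-east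

**First step.** With this step alone, the catalyst at 0.0650 mM gives a pseudo-first-order half-life of 0.167 d for starting material. No isomer forms, so by my reckoning the share of target is 100% in each vessel.

**Second step.** Adding it takes you from kinetic towards thermodynamic control, and the share falls towards 66.2%. Forward and back rates together give 0.731 d⁻¹. The excess share over that level therefore halves in each drift life, 0.949 d. Target forms faster than it drifts, so I take age as time since entering.

In north-east, with one age, the excess decays exponentially over 2.5 d, giving 71.6%. In the south-east tank, with its spread of ages, the excess is divided by one plus the drift rate times the mean stay, giving 78.1%. In west, ages run evenly from zero to 2.50 d, and averaging the decay gives 81.7%.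

**Last step.** Isomer returns slowly, with a forward half-life of 31 d against 2.5 d. Starting material also leaks straight to isomer, at 2.71% of its rate to target. I keep my numbers, expect shifts of about that size, and rank west first.

**The forecast.** It chose west, with 76.9% for south-east, 80.9% for west and 71.8% for north-east, reasoning that “the set-up that keeps the material youngest retains the most target”.

**The result.** The simulation gives west as best, with 76.9% for south-east, 80.9% for west and 71.9% for north-east. The forecast held.

**Why north-east falls.** The turning of target into isomer, both ways, is the main reason for the share in north-east: without that step, north-east gives 95.1% instead of 71.9%. Material in north-east is 2.63 drift lives old at the end, whereas dosed material in west averages 1.32.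

**Later reading.** Read west at 6.0 d, and the ages run from 3.50 d to 6.0 d, so the drift life gives 67.4%. The simulation gives 67.4%.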